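**Retrosynthetic overview**
- The target is reached by desilylation and a Felkin–Anh ketone reduction (sets C7) of a trans-3-aroyl-4-benzyl-tetrahydrofuran.
- The tetrahydrofuran ring is formed last, by cyclisation of a silyl enol ether onto an oxocarbenium ion from a MOM ether (adds C9); C8 is set trans by equilibration.
- The γ-hydroxy ketone precursor comes from an aryllithium and an (R)-β-(arylmethyl)-γ-butyrolactone, whose carbonyl carbon becomes C7.
- The lactone ring is formed first, by an enantioselective, desymmetrising carbonylative ring expansion of a prochiral 3-(arylmethyl)oxetane (sets C8').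
- The oxetane comes from Ni cross-electrophile coupling of one aryl bromide (used twice; made from 4-bromophenol) with 3-(bromomethyl)oxetane.

Assumption: lignan numbering (C7/C8/C9, C7'/C8'/C9') is used in the explanations; Ar = 3,5-dimethoxy-4-[tri(propan-2-yl)silyloxy]phenyl; salen = N,N'-bis(3,5-di-tert-butylsalicylidene)cyclohexane-1,2-diamine dianion; the sense of induction of the new catalyst in step 5 is not known in advance, so the ligand enantiomer that gives the R lactone is used (written R,R; its mirror image is equally available).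

**Step 1**
Reactants: 1 4-bromophenol
Product: 2 4-bromo-2,6-diiodophenol
Conditions: NIS (2.2 equiv), TsOH·H2O (10 mol %), MeCN, rt
Reagents that add atoms: N-iodosuccinimide, O=C1CCC(=O)N1I
Why: Electrophilic aromatic iodination; the para position is blocked by bromine, so the phenol is iodinated at both ortho positions.

**Step 2**
Reactants: 2 4-bromo-2,6-diiodophenol
Product: 3 4-bromo-2,6-dimethoxyphenol
Conditions: NaOMe (6 equiv), CuBr (15 mol %), MeOH/DMF, 80 °C; then aq HCl
Reagents that add atoms: sodium methoxide, C[O-].[Na+]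
Why: Copper-catalysed Ullmann-type methoxylation; the two C–I bonds ortho to the phenoxide react below the temperature at which the electron-rich para C–Br bond is attacked.

**Step 3**
Reactants: 3 4-bromo-2,6-dimethoxyphenol
Product: 4 (4-bromo-2,6-dimethoxyphenoxy)tri(propan-2-yl)silane
Conditions: TIPSCl, imidazole, DMF, 40 °C
Reagents that add atoms: chlorotri(propan-2-yl)silane, CC(C)[Si](Cl)(C(C)C)C(C)C
Why: Silyl ether formation; the bulky TIPS group survives the organolithium, Lewis acid and hydride steps and is removed by fluoride at the end.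

**Step 4**
Reactants: 4 (4-bromo-2,6-dimethoxyphenoxy)tri(propan-2-yl)silane; 5 3-(bromomethyl)oxetane
Product: 6 3-(ArCH2)oxetane
Conditions: NiBr2(dme) (10 mol %), 4,4'-di-tert-butyl-2,2'-bipyridine (10 mol %), Zn (2 equiv), NaI (25 mol %), DMA, 60 °C
Reagents that add atoms: none
Why: Nickel-catalysed reductive cross-electrophile coupling of an aryl bromide with a primary alkyl bromide; no organometallic reagent is formed, so the oxetane and silyl ether are untouched.

**Step 5**
Reactants: 6 3-(ArCH2)oxetane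
Product: 7 (4R)-4-(ArCH2)oxolan-2-one
Conditions: [(R,R)-(salen)Cr(thf)2][Co(CO)4] (5 mol %), CO (60 bar), DME, 60 °C
Reagents that add atoms: carbon monoxide, [C-]#[O+]
Why: Proposed new method: enantioselective desymmetrising carbonylative ring expansion of a prochiral 3-substituted oxetane; the chiral trivalent chromium cation binds the oxetane oxygen, the tetracarbonylcobaltate anion opens one of the two enantiotopic O–CH2 bonds by SN2 attack, the alkyl group shifts from cobalt to a CO ligand (1,2-migratory insertion), and the chromium alkoxide closes onto the acyl cobalt to release the five-membered lactone, so the choice of CH2 sets C8' as R; the closest known reactions are the racemic Lewis acid/[Co(CO)4]− carbonylation of oxetanes to γ-butyrolactones, the enantioselective carbonylation of meso-epoxides, and the (salen)Co-catalysed enantioselective intramolecular opening of 3-substituted oxetanes.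

**Step 6**
Reactants: 4 (4-bromo-2,6-dimethoxyphenoxy)tri(propan-2-yl)silane; 7 (4R)-4-(ArCH2)oxolan-2-one
Product: 10 (3R)-4-hydroxy-1-Ar-3-(ArCH2)butan-1-one, via aryllithium 8 (not isolated), via lithium lactolate 9 (not isolated)
Conditions: 4, n-BuLi, THF, −78 °C; then 7, −78 °C; then H2O
Reagents that add atoms: none
Why: Br/Li exchange, then nucleophilic addition of the aryllithium to the lactone; the lithium lactolate is stable at −78 °C, which prevents double addition, and gives the γ-hydroxy ketone on quench without touching C8'.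

**Step 7**
Reactants: 10 (3R)-4-hydroxy-1-Ar-3-(ArCH2)butan-1-one
Product: 11 (3R)-4-(methoxymethoxy)-1-Ar-3-(ArCH2)butan-1-one
Conditions: MOMCl, i-Pr2NEt, CH2Cl2, 0 °C to rt
Reagents that add atoms: chloromethyl methyl ether, COCCl
Why: Standard O-alkylation of the primary alcohol to its MOM ether, which stores the future C9 as a latent oxocarbenium ion.

**Step 8**
Reactants: 11 (3R)-4-(methoxymethoxy)-1-Ar-3-(ArCH2)butan-1-one
Product: 13 [(3R,4R)-4-(ArCH2)oxolan-3-yl](Ar)methanone, via silyl enol ether 12 (not isolated)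
Conditions: TMSOTf (2.2 equiv), i-Pr2NEt (2.5 equiv), CH2Cl2, −78 to 0 °C; aq NaHCO3; then DBU (cat.), CH2Cl2, rt
Reagents that add atoms: none
Why: One-pot silyl enol ether formation and intramolecular Mukaiyama-type addition to the oxocarbenium ion released from the MOM ether (the same tethered enolate/oxocarbenium pair as in Lewis acid ring contractions of 4,5-dihydro-1,3-dioxepines to 3-acyltetrahydrofurans) closes the tetrahydrofuran ring; C8 is α to the ketone and DBU equilibrates it to the more stable trans (3R,4R) isomer.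

**Step 9**
Reactants: 13 [(3R,4R)-4-(ArCH2)oxolan-3-yl](Ar)methanone
Product: 14 (S)-[(3R,4R)-4-(ArCH2)oxolan-3-yl](Ar)methanol
Conditions: LiBH(s-Bu)3 (L-Selectride), THF, −78 °C; then H2O
Reagents that add atoms: none
Why: Felkin–Anh-controlled hydride reduction; with C8' as the large group anti to the bulky hydride and C9 inside, attack gives the (S)-carbinol, and the chelation model (Li between C=O and the ring oxygen) predicts the same face.

**Step 10**
Reactants: 14 (S)-[(3R,4R)-4-(ArCH2)oxolan-3-yl](Ar)methanol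
Product: 15 4-[(S)-hydroxy{(3R,4R)-4-[(4-hydroxy-3,5-dimethoxyphenyl)methyl]oxolan-3-yl}methyl]-2,6-dimethoxyphenol
Conditions: Bu4NF (2.5 equiv), AcOH (2.5 equiv), THF, 0 °C
Reagents that add atoms: none
Why: Fluoride cleavage of the two aryl silyl ethers; acetic acid buffers the phenoxides so the p-hydroxybenzylic alcohol does not eliminate to a quinone methide.

**Compound list**
1 | 4-bromophenol | Oc1ccc(Br)cc1 | starting material
2 | 4-bromo-2,6-diiodophenol | Oc1c(I)cc(Br)cc1I | intermediate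
3 | 4-bromo-2,6-dimethoxyphenol | COc1cc(Br)cc(OC)c1O | intermediate
4 | (4-bromo-2,6-dimethoxyphenoxy)tri(propan-2-yl)silane | COc1cc(Br)cc(OC)c1O[Si](C(C)C)(C(C)C)C(C)C | intermediate
5 | 3-(bromomethyl)oxetane | BrCC1COC1 | starting material
6 | 3-({3,5-dimethoxy-4-[tri(propan-2-yl)silyloxy]phenyl}methyl)oxetane | COc1cc(CC2COC2)cc(OC)c1O[Si](C(C)C)(C(C)C)C(C)C | intermediate
7 | (4R)-4-({3,5-dimethoxy-4-[tri(propan-2-yl)silyloxy]phenyl}methyl)oxolan-2-one | COc1cc(C[C@H]2COC(=O)C2)cc(OC)c1O[Si](C(C)C)(C(C)C)C(C)C | intermediate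
8 | {3,5-dimethoxy-4-[tri(propan-2-yl)silyloxy]phenyl}lithium | [Li]c1cc(OC)c(O[Si](C(C)C)(C(C)C)C(C)C)c(OC)c1 | intermediate (not isolated)
9 | lithium (4R)-2-Ar-4-(ArCH2)oxolan-2-olate (both C2 epimers) | [Li]OC1(c2cc(OC)c(O[Si](C(C)C)(C(C)C)C(C)C)c(OC)c2)C[C@@H](Cc2cc(OC)c(O[Si](C(C)C)(C(C)C)C(C)C)c(OC)c2)CO1 | intermediate (not isolated)
10 | (3R)-4-hydroxy-1-Ar-3-(ArCH2)butan-1-one | COc1cc(cc(OC)c1O[Si](C(C)C)(C(C)C)C(C)C)C(=O)C[C@@H](Cc1cc(OC)c(O[Si](C(C)C)(C(C)C)C(C)C)c(OC)c1)CO | intermediate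
11 | (3R)-4-(methoxymethoxy)-1-Ar-3-(ArCH2)butan-1-one | COc1cc(cc(OC)c1O[Si](C(C)C)(C(C)C)C(C)C)C(=O)C[C@@H](Cc1cc(OC)c(O[Si](C(C)C)(C(C)C)C(C)C)c(OC)c1)COCOC | intermediate
12 | (1Z,3R)-4-(methoxymethoxy)-1-Ar-3-(ArCH2)-1-(trimethylsilyloxy)but-1-ene | COc1cc(cc(OC)c1O[Si](C(C)C)(C(C)C)C(C)C)/C(O[Si](C)(C)C)=C/[C@@H](Cc1cc(OC)c(O[Si](C(C)C)(C(C)C)C(C)C)c(OC)c1)COCOC | intermediate (not isolated)
13 | [(3R,4R)-4-(ArCH2)oxolan-3-yl](Ar)methanone | COc1cc(C[C@H]2COC[C@@H]2C(=O)c2cc(OC)c(O[Si](C(C)C)(C(C)C)C(C)C)c(OC)c2)cc(OC)c1O[Si](C(C)C)(C(C)C)C(C)C | intermediate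
14 | (S)-[(3R,4R)-4-(ArCH2)oxolan-3-yl](Ar)methanol | COc1cc(C[C@H]2COC[C@@H]2[C@H](O)c2cc(OC)c(O[Si](C(C)C)(C(C)C)C(C)C)c(OC)c2)cc(OC)c1O[Si](C(C)C)(C(C)C)C(C)C | intermediate
15 | 4-[(S)-hydroxy{(3R,4R)-4-[(4-hydroxy-3,5-dimethoxyphenyl)methyl]oxolan-3-yl}methyl]-2,6-dimethoxyphenol | COc1cc(C[C@H]2COC[C@@H]2[C@H](O)c2cc(OC)c(O)c(OC)c2)cc(OC)c1O | target

**Totals**
Total step count: 10. Longest linear sequence: 10 steps (compound 4 enters twice, at steps 4 and 6).

**Three steps most likely to fail**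

Step 5 (the proposed new reaction). The risks are low enantioselectivity, slow carbonylation of the oxetane, and cationic oligomerisation. The fallback uses known chemistry, sets out from 4 and comes back at 7. Compound 4 is lithiated to 8 (n-BuLi, THF, −78 °C) and allylated with allyl bromide (CuBr·SMe2 cat.) to 5-allyl-1,3-dimethoxy-2-[tri(propan-2-yl)silyloxy]benzene F1. Cycloaddition with dichloroketene (Cl3CCOCl, Zn(Cu), Et2O) gives 2,2-dichloro-3-(ArCH2)cyclobutan-1-one F2. Zn/AcOH dechlorination gives the prochiral 3-(ArCH2)cyclobutan-1-one F3. A known catalytic asymmetric Baeyer–Villiger oxidation (Sc(OTf)3/chiral N,N'-dioxide with m-CPBA, or a cyclohexanone monooxygenase) then gives 7, again with a ring expansion as the stereodefining event.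

Step 8. The risks are intermolecular alkylation of the enol silane and attack of the electron-rich benzyl ring on the oxocarbenium ion. The fallback sets out from 10 and comes back at 13. Heating 10 with N,N-dimethylformamide dimethyl acetal (toluene, 100 °C) gives the enaminone (3R)-2-[(dimethylamino)methylidene]-4-hydroxy-1-Ar-3-(ArCH2)butan-1-one F4. TsOH (cat.) in CH2Cl2 closes it through the iminium tautomer (5-exo-trig) with loss of dimethylamine to [(4R)-4-(ArCH2)-4,5-dihydrofuran-3-yl](Ar)methanone F5. H2 (1 atm), Pd/C, EtOAc saturates the enol ether double bond, mainly from the face opposite the benzyl group, to the cis ketone [(3S,4R)-4-(ArCH2)oxolan-3-yl](Ar)methanone F6. DBU (cat.) epimerises C8 to 13.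

Step 9. The risk is a poor or inverted Felkin ratio at C7. The fallback sets out from 13 and comes back at 14. Reduction under conditions that favour the other epimer (for example NaBH4, CeCl3·7H2O, MeOH, −40 °C) gives (R)-[(3R,4R)-4-(ArCH2)oxolan-3-yl](Ar)methanol F7. Mitsunobu inversion (4-nitrobenzoic acid, PPh3, DIAD, toluene, 0 °C) gives (S)-[(3R,4R)-4-(ArCH2)oxolan-3-yl](Ar)methyl 4-nitrobenzoate F8. LiOH, THF/H2O, 0 °C gives 14.

Further compounds
F1 | step 5 | 5-allyl-1,3-dimethoxy-2-[tri(propan-2-yl)silyloxy]benzene | COc1cc(CC=C)cc(OC)c1O[Si](C(C)C)(C(C)C)C(C)C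
F2 | step 5 | 2,2-dichloro-3-(ArCH2)cyclobutan-1-one (racemic) | COc1cc(CC2CC(=O)C2(Cl)Cl)cc(OC)c1O[Si](C(C)C)(C(C)C)C(C)C
F3 | step 5 | 3-(ArCH2)cyclobutan-1-one | COc1cc(CC2CC(=O)C2)cc(OC)c1O[Si](C(C)C)(C(C)C)C(C)C
F4 | step 8 | (3R)-2-[(dimethylamino)methylidene]-4-hydroxy-1-Ar-3-(ArCH2)butan-1-one | COc1cc(cc(OC)c1O[Si](C(C)C)(C(C)C)C(C)C)C(=O)C(=CN(C)C)[C@@H](Cc1cc(OC)c(O[Si](C(C)C)(C(C)C)C(C)C)c(OC)c1)CO
F5 | step 8 | [(4R)-4-(ArCH2)-4,5-dihydrofuran-3-yl](Ar)methanone | COc1cc(C[C@H]2COC=C2C(=O)c2cc(OC)c(O[Si](C(C)C)(C(C)C)C(C)C)c(OC)c2)cc(OC)c1O[Si](C(C)C)(C(C)C)C(C)C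
F6 | step 8 | [(3S,4R)-4-(ArCH2)oxolan-3-yl](Ar)methanone | COc1cc(C[C@H]2COC[C@H]2C(=O)c2cc(OC)c(O[Si](C(C)C)(C(C)C)C(C)C)c(OC)c2)cc(OC)c1O[Si](C(C)C)(C(C)C)C(C)C
F7 | step 9 | (R)-[(3R,4R)-4-(ArCH2)oxolan-3-yl](Ar)methanol | COc1cc(C[C@H]2COC[C@@H]2[C@@H](O)c2cc(OC)c(O[Si](C(C)C)(C(C)C)C(C)C)c(OC)c2)cc(OC)c1O[Si](C(C)C)(C(C)C)C(C)C
F8 | step 9 | (S)-[(3R,4R)-4-(ArCH2)oxolan-3-yl](Ar)methyl 4-nitrobenzoate | COc1cc(C[C@H]2COC[C@@H]2[C@H](OC(=O)c2ccc(cc2)[N+](=O)[O-])c2cc(OC)c(O[Si](C(C)C)(C(C)C)C(C)C)c(OC)c2)cc(OC)c1O[Si](C(C)C)(C(C)C)C(C)C
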